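**Retrosynthetic overview**

- Feature: the C40 chain on C3 of the 2-methyl-1,4-naphthoquinone bicycle (numbered from C1', the ring-bound CH2, to C32') has eight prenyl units and seven E trisubstituted alkenes; the CH2–CH2 bond C16'–C17' divides it into two all-E C20 units, and menaquinone-4 already carries both rings and C1'–C16'.
- Last disconnections: quinone 14 from its quinol dimethyl ether 13 (oxidative demethylation); 13 from the C17' phenyl sulfone 12 (reductive C–S cleavage).
- Key disconnection C16'–C17': 12 from lithiated geranylgeranyl phenyl sulfone 11 and the 16'-bromide 6.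
- Bromide 6 from menaquinone-4 (1) by reductive methylation, oxidation of the terminal E-methyl and bromination; sulfone 10 from geranylgeraniol 7 through bromide 8 and sodium benzenesulfinate 9.
- Rings: none is formed; both rings of the naphthoquinone come intact from 1.

Key step: step 6

Remark on the chemistry: all-E menatetrenone and all-E geranylgeraniol are taken as commercial. The lithiated sulfone 11 is drawn with a C–Li bond for bookkeeping, although it is a delocalised allyl anion.

**Route**

Step 1
Reactants: 1 menatetrenone (menaquinone-4, all-E)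
Product: 3 menaquinol-4 dimethyl ether (2-[(2E,6E,10E)-geranylgeranyl]-1,4-dimethoxy-3-methylnaphthalene), via menaquinol-4 2 (not isolated)
Conditions: Na2S2O4, Et2O/H2O, rt, Ar; organic layer dried and concentrated; then NaH, MeI, THF/DMF, 0 °C to rt
Reagents that add atoms: iodomethane, CI
Why: Dithionite reduces the quinone to the hydroquinone, whose bis-phenoxide undergoes double Williamson O-methylation, so the ring is masked against the carbanion and the hydride used later.

Step 2
Reactants: 3 menaquinol-4 dimethyl ether
Product: 5 (2'E,6'E,10'E,14'E)-16'-hydroxymenaquinol-4 dimethyl ether, via 16'-oxo enal 4 (not isolated)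
Conditions: SeO2 (cat.), t-BuOOH, salicylic acid (cat.), CH2Cl2, 0 °C to rt, stopped at partial conversion; crude then NaBH4, EtOH, 0 °C; unreacted 3 recycled
Reagents that add atoms: selenium dioxide, O=[Se]=O; tert-butyl hydroperoxide, CC(C)(C)OO
Why: The Sharpless catalytic SeO2 allylic oxidation (ene reaction, then [2,3]-sigmatropic shift of the allylseleninic acid) should attack the most accessible, terminal gem-dimethyl alkene at its E-methyl, which fixes C14'=C15' as E, and NaBH4 converts the over-oxidised enal 4 into the same alcohol by 1,2-reduction.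

Step 3
Reactants: 5 (all-E)-16'-hydroxymenaquinol-4 dimethyl ether
Product: 6 (all-E)-16'-bromomenaquinol-4 dimethyl ether
Conditions: PBr3, Et2O, −10 °C, dark; used crude at once
Reagents that add atoms: phosphorus tribromide, BrP(Br)Br
Why: Bromination of a primary allylic alcohol through its phosphite ester is an SN2 displacement at the unhindered CH2, which should leave the C14'=C15' geometry and the aryl methyl ethers untouched at low temperature.

Step 4
Reactants: 7 (2E,6E,10E)-geranylgeraniol
Product: 8 (2E,6E,10E)-geranylgeranyl bromide
Conditions: PBr3, Et2O, −10 °C; used crude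
Reagents that add atoms: phosphorus tribromide, BrP(Br)Br
Why: The same low-temperature PBr3 bromination of a primary allylic alcohol is the standard entry to prenyl bromides with retention of the 2E geometry.

Step 5
Reactants: 8 geranylgeranyl bromide; 9 sodium benzenesulfinate
Product: 10 (2E,6E,10E)-geranylgeranyl phenyl sulfone
Conditions: DMF, rt
Reagents that add atoms: none
Why: The ambident sulfinate anion alkylates at its soft sulfur atom in an SN2 displacement of the primary allylic bromide, giving the sulfone directly.

Step 6
Reactants: 10 geranylgeranyl phenyl sulfone; 6 (all-E)-16'-bromomenaquinol-4 dimethyl ether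
Product: 12 17'-(phenylsulfonyl)menaquinol-8 dimethyl ether (all-E, racemic at C17'), via lithiated sulfone 11 (not isolated)
Conditions: 10 (slight excess), n-BuLi, THF, −78 °C; then 6, THF/DMPU, −78 to −20 °C
Reagents that add atoms: none
Why: n-BuLi removes a proton from the CH2 between the sulfonyl group and C18'=C19' to give the sulfonyl-stabilised allyllithium 11, whose α-carbon displaces bromide from the primary allylic CH2Br of 6 by SN2 and so forms the C16'–C17' bond. The closest known reaction type is the alkylation of prenyl sulfone anions with allylic halides used for head-to-tail assembly of polyprenyl chains. No ring is closed. The new stereocentre at C17' forms without control, so 12 is racemic, and this is harmless because step 7 replaces the sulfonyl group by hydrogen. The step needs α- over γ-attack of the anion, secured by charge localisation next to sulfur and by the fully substituted γ-carbon C19', and SN2 over SN2' at the electrophile, secured by the open CH2Br compared with the more hindered C14'. All seven E alkenes lie outside the reacting centres, and the dimethyl ether keeps the ring inert to the carbanion.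

Step 7
Reactants: 12 17'-(phenylsulfonyl)menaquinol-8 dimethyl ether
Product: 13 menaquinol-8 dimethyl ether (all-E)
Conditions: LiBHEt3, PdCl2(dppp) (cat.), THF, 0 °C
Reagents that add atoms: none
Why: In this palladium-catalysed reductive desulfonylation of an allylic sulfone, zerovalent palladium (formed from the divalent PdCl2(dppp) by the hydride) ionises the C17'–S bond to a π-allylpalladium complex, and hydride is delivered to the less substituted terminus C17', so C18'=C19' should stay in place as the E alkene while the aryl methyl ethers are inert at 0 °C.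

Step 8
Reactants: 13 menaquinol-8 dimethyl ether
Product: 14 menaquinone-8
Conditions: (NH4)2Ce(NO3)6, MeCN/CH2Cl2/H2O, 0 °C, short reaction time
Reagents that add atoms: water, O
Why: Oxidative demethylation by tetravalent cerium proceeds through the arene radical cation, which takes up water and loses methanol to give the 1,4-naphthoquinone, while the isolated trisubstituted alkenes should survive the brief cold treatment.

**Compound list**

1 | menatetrenone (menaquinone-4, all-E) | CC(C)=CCC/C(C)=C/CC/C(C)=C/CC/C(C)=C/CC1=C(C)C(=O)c2ccccc2C1=O | starting material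
2 | menaquinol-4 (hydroquinone of 1) | CC(C)=CCC/C(C)=C/CC/C(C)=C/CC/C(C)=C/Cc1c(C)c(O)c2ccccc2c1O | intermediate
3 | menaquinol-4 dimethyl ether | CC(C)=CCC/C(C)=C/CC/C(C)=C/CC/C(C)=C/Cc1c(C)c(OC)c2ccccc2c1OC | intermediate
4 | (all-E)-16'-oxomenaquinol-4 dimethyl ether (terminal enal) | O=C/C(C)=C/CC/C(C)=C/CC/C(C)=C/CC/C(C)=C/Cc1c(C)c(OC)c2ccccc2c1OC | intermediate
5 | (all-E)-16'-hydroxymenaquinol-4 dimethyl ether | OC/C(C)=C/CC/C(C)=C/CC/C(C)=C/CC/C(C)=C/Cc1c(C)c(OC)c2ccccc2c1OC | intermediate
6 | (all-E)-16'-bromomenaquinol-4 dimethyl ether | BrC/C(C)=C/CC/C(C)=C/CC/C(C)=C/CC/C(C)=C/Cc1c(C)c(OC)c2ccccc2c1OC | intermediate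
7 | (2E,6E,10E)-geranylgeraniol | CC(C)=CCC/C(C)=C/CC/C(C)=C/CC/C(C)=C/CO | starting material
8 | (2E,6E,10E)-geranylgeranyl bromide | CC(C)=CCC/C(C)=C/CC/C(C)=C/CC/C(C)=C/CBr | intermediate
9 | sodium benzenesulfinate | [Na+].[O-]S(=O)c1ccccc1 | starting material
10 | (2E,6E,10E)-geranylgeranyl phenyl sulfone | CC(C)=CCC/C(C)=C/CC/C(C)=C/CC/C(C)=C/CS(=O)(=O)c1ccccc1 | intermediate
11 | α-lithio geranylgeranyl phenyl sulfone | CC(C)=CCC/C(C)=C/CC/C(C)=C/CC/C(C)=C/C([Li])S(=O)(=O)c1ccccc1 | intermediate
12 | 17'-(phenylsulfonyl)menaquinol-8 dimethyl ether (all-E, racemic at C17') | CC(C)=CCC/C(C)=C/CC/C(C)=C/CC/C(C)=C/C(S(=O)(=O)c1ccccc1)C/C(C)=C/CC/C(C)=C/CC/C(C)=C/CC/C(C)=C/Cc1c(C)c(OC)c2ccccc2c1OC | intermediate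
13 | menaquinol-8 dimethyl ether (all-E) | CC(C)=CCC/C(C)=C/CC/C(C)=C/CC/C(C)=C/CC/C(C)=C/CC/C(C)=C/CC/C(C)=C/CC/C(C)=C/Cc1c(C)c(OC)c2ccccc2c1OC | intermediate
14 | menaquinone-8 | CC(C)=CCC/C(C)=C/CC/C(C)=C/CC/C(C)=C/CC/C(C)=C/CC/C(C)=C/CC/C(C)=C/CC/C(C)=C/CC1=C(C)C(=O)c2ccccc2C1=O | target

**Step count**

Total: 8 steps. Longest linear sequence: 6 steps (1 to 3 to 5 to 6 to 12 to 13 to 14; steps 1, 2, 3, 6, 7, 8).

**Steps most likely to fail**

Step 2. The allylic oxidation may lose site selectivity among the four trisubstituted alkenes, run on to over-oxidised material, or stall at low conversion. The fallback sets out from 3 and comes back at 5, and it rebuilds the chain terminus instead of oxidising it. NBS in THF/H2O at 0 °C, where the terminal alkene of a polyprenyl chain reacts first, would give the terminal bromohydrin F1. K2CO3 in MeOH would close it to the terminal epoxide F2. HIO4 in THF/H2O would cleave the epoxide, with loss of acetone, to the C14' aldehyde F3. Wittig reaction with the stabilised ylide Ph3P=C(CH3)CO2Et in CH2Cl2 would give the E α-methyl enoate F4. Reduction with i-Bu2AlH in toluene at −78 °C would then give alcohol 5 with C14'=C15' already E.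

Step 6. Proton transfer between product and anion leading to double alkylation, elimination of HBr from the allylic bromide, or γ-attack of the anion may erode the coupling. The fallback sets out from 7 and 6 and comes back at 13, and it forms the same C16'–C17' bond without sulfur. MsCl, LiCl and 2,4,6-collidine in DMF at 0 °C would convert 7 into geranylgeranyl chloride F5. Active barium (from BaI2 and lithium biphenylide in THF) at −78 °C would turn it into geranylgeranylbarium chloride F6. Allylbarium reagents are known to couple with allylic bromides at their α-carbon with retention of alkene geometry, so F6 and 6 at −78 °C should give 13 directly, and steps 6 and 7 fall away.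

Step 7. Isomerisation of the π-allylpalladium intermediate may scramble the C18'=C19' geometry, or hydride delivery to the wrong allyl terminus may shift the double bond. The fallback sets out from 12 and comes back at 13 with no new isolated compound. It replaces the π-allyl hydride pathway by single-electron cleavage of the C–S bond with sodium amalgam, Na(Hg), buffered with Na2HPO4 in MeOH/THF at −20 °C. These conditions spare the naphthalene ring and the aryl ethers. Any positional isomer would be removed by chromatography on AgNO3-impregnated silica.

**Further compounds**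

F1 | step 2 | 14'-bromo-15'-hydroxy-14',15'-dihydromenaquinol-4 dimethyl ether (racemic terminal bromohydrin) | CC(C)(O)C(Br)CC/C(C)=C/CC/C(C)=C/CC/C(C)=C/Cc1c(C)c(OC)c2ccccc2c1OC
F2 | step 2 | 14',15'-epoxy-14',15'-dihydromenaquinol-4 dimethyl ether (racemic terminal epoxide) | CC1(C)OC1CC/C(C)=C/CC/C(C)=C/CC/C(C)=C/Cc1c(C)c(OC)c2ccccc2c1OC
F3 | step 2 | C14' aldehyde (15',16'-dinor chain, all-E) of menaquinol-4 dimethyl ether | O=CCC/C(C)=C/CC/C(C)=C/CC/C(C)=C/Cc1c(C)c(OC)c2ccccc2c1OC
F4 | step 2 | ethyl (all-E) ester of menaquinol-4 dimethyl ether 16'-oic acid | CCOC(=O)/C(C)=C/CC/C(C)=C/CC/C(C)=C/CC/C(C)=C/Cc1c(C)c(OC)c2ccccc2c1OC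
F5 | step 6 | (2E,6E,10E)-geranylgeranyl chloride | CC(C)=CCC/C(C)=C/CC/C(C)=C/CC/C(C)=C/CCl
F6 | step 6 | (2E,6E,10E)-geranylgeranylbarium chloride | CC(C)=CCC/C(C)=C/CC/C(C)=C/CC/C(C)=C/C[Ba]Cl
F0 | step 7 | none | none
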